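**Retrosynthetic overview**

- The strategy rests on ring A of the 6-linked flavone. Its C6 carries C8 of the other flavone and lies between the hydroxylated C5 and C7, so C5–C6–C7 is an arylmalonyl unit. C8, C8a and C4a are the methyl carbon and two ring carbons of a 2-aryl-6-methyl-4-pyranone (ring C).
- The last disconnection removes three benzyl ethers. The key disconnection cuts C7–C8 and C4a–C5 of that ring A, giving a flavon-8-yl(chlorocarbonyl)ketene and a 4-silyloxy-2-methylene-2H-pyran.
- The ketene comes from the flavon-8-ylmalonic acid, made by malonate arylation of the 8-iodoflavone. The 8-linked flavone is built first (ring A from the acetophenone, ring C by oxidative chalcone cyclisation).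
- The methylenepyran comes from a 2-aryl-6-methyl-4-pyranone (ring C of the 6-linked flavone), made by dianion aroylation and cyclodehydration.
- Ring order: ring C of the 8-linked flavone, then the pyranone ring C of the 6-linked flavone, then its ring A in the key step.

Key step: step 11

Remark: the target SMILES fixes no configuration at the hindered C8–C6 biaryl axis, so the route is planned for the racemic atropisomer; the target has no stereocentre.

**Route**

Step 1
Reactants: 1 2,6-dihydroxy-4-methoxyacetophenone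
Product: 2 1-(2-benzyloxy-6-hydroxy-4-methoxyphenyl)ethanone
Conditions: BnBr (1.05 equiv), K2CO3, acetone, reflux
Reagents that add atoms: benzyl bromide, BrCc1ccccc1
Why: Williamson etherification; after the first alkylation the remaining hydroxyl is locked in a hydrogen bond to the acetyl carbonyl, so mono-benzylation should be clean.

Step 2
Reactants: 2 1-(2-benzyloxy-6-hydroxy-4-methoxyphenyl)ethanone; 3 4-(benzyloxy)benzaldehyde
Product: 4 (E)-1-(2-benzyloxy-6-hydroxy-4-methoxyphenyl)-3-(4-benzyloxyphenyl)prop-2-en-1-one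
Conditions: KOH, EtOH/H2O, rt; then aq. HCl
Reagents that add atoms: none
Why: Claisen–Schmidt condensation of a methyl ketone with a non-enolisable aldehyde; dehydration of the aldol gives the conjugated E-enone, and the benzyl ethers are inert to alkali.

Step 3
Reactants: 4 (E)-1-(2-benzyloxy-6-hydroxy-4-methoxyphenyl)-3-(4-benzyloxyphenyl)prop-2-en-1-one
Product: 5 5-benzyloxy-2-(4-benzyloxyphenyl)-7-methoxy-4H-chromen-4-one
Conditions: I2 (10 mol %), DMSO, 130 °C
Reagents that add atoms: none
Why: iodine-mediated oxidative cyclisation of a 2'-hydroxychalcone to a flavone, with DMSO as terminal oxidant regenerating iodine; it is a standard method for benzyl-protected flavones.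

Step 4
Reactants: 5 5-benzyloxy-2-(4-benzyloxyphenyl)-7-methoxy-4H-chromen-4-one
Product: 6 5-benzyloxy-2-(4-benzyloxyphenyl)-8-iodo-7-methoxy-4H-chromen-4-one
Conditions: NIS (1.1 equiv), TFA (cat.), CH2Cl2/MeCN, 0 °C to rt
Reagents that add atoms: N-iodosuccinimide, O=C1CCC(=O)N1I
Why: electrophilic aromatic iodination; fully O-alkylated 5,7-dioxygenated flavones react at C8 (ortho to the 7-alkoxy group, para to the 5-alkoxy group), whereas C6 is flanked by two alkoxy groups and the other rings are far less electron-rich.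

Step 5
Reactants: 6 5-benzyloxy-2-(4-benzyloxyphenyl)-8-iodo-7-methoxy-4H-chromen-4-one; 7 dimethyl malonate
Product: 8 dimethyl 2-[5-benzyloxy-2-(4-benzyloxyphenyl)-7-methoxy-4-oxo-4H-chromen-8-yl]malonate
Conditions: Pd2(dba)3 (cat.), P(t-Bu)3·HBF4 (cat.), K3PO4, PhMe, 80 °C
Reagents that add atoms: none
Why: palladium-catalysed α-arylation of a malonate enolate; the bulky electron-rich phosphine supports oxidative addition to the electron-rich iodide and reductive elimination from the hindered arylpalladium malonate, and the weak base leaves the flavone untouched.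

Step 6
Reactants: 8 dimethyl 2-[5-benzyloxy-2-(4-benzyloxyphenyl)-7-methoxy-4-oxo-4H-chromen-8-yl]malonate
Product: 9 2-[5-benzyloxy-2-(4-benzyloxyphenyl)-7-methoxy-4-oxo-4H-chromen-8-yl]malonic acid
Conditions: LiOH·H2O, THF/MeOH/H2O, rt; then 1 M HCl, 0 °C
Reagents that add atoms: lithium hydroxide (hydroxide oxygen), [Li+].[OH-]
Why: ester saponification; mild hydroxide at room temperature should not open the flavone ring, and cold acidification with drying below room temperature keeps the arylmalonic acid from decarboxylating.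

Step 7
Reactants: 9 2-[5-benzyloxy-2-(4-benzyloxyphenyl)-7-methoxy-4-oxo-4H-chromen-8-yl]malonic acid
Product: 11 [5-benzyloxy-2-(4-benzyloxyphenyl)-7-methoxy-4-oxo-4H-chromen-8-yl](chlorocarbonyl)ketene, via arylmalonyl dichloride 10 (not isolated)
Conditions: (COCl)2 (2.2 equiv), DMF (cat.), CH2Cl2, 0 °C to rt; then PhMe, 80 °C, Ar sweep; evaporation, crude used as a PhMe solution
Reagents that add atoms: oxalyl chloride, O=C(Cl)C(=O)Cl
Why: the known conversion of arylmalonic acids into aryl(chlorocarbonyl)ketenes, by acid chloride formation and thermal 1,2-loss of HCl from the dichloride; the di-ortho-substituted electron-rich aryl group favours and stabilises the ketene, and all by-products are volatile.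

Step 8
Reactants: 12 acetylacetone; 13 methyl 4-(benzyloxy)benzoate
Product: 14 1-(4-benzyloxyphenyl)hexane-1,3,5-trione
Conditions: 12 (2 equiv), LDA (4 equiv), THF, 0 °C; then 13, 0 °C to rt; aq. HCl
Reagents that add atoms: none
Why: Claisen-type aroylation of the 1,3-diketone dianion at its terminal, more basic carbanion; the second equivalent of dianion absorbs the proton of the more acidic triketone.

Step 9
Reactants: 14 1-(4-benzyloxyphenyl)hexane-1,3,5-trione
Product: 15 2-(4-benzyloxyphenyl)-6-methyl-4H-pyran-4-one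
Conditions: p-TsOH·H2O (cat.), PhMe, reflux, Dean–Stark
Reagents that add atoms: none
Why: acid-catalysed cyclodehydration of a 1,3,5-triketone; the terminal enol oxygen adds to the other terminal carbonyl and loses water, and only this 4-pyranone constitution is possible.

Step 10
Reactants: 15 2-(4-benzyloxyphenyl)-6-methyl-4H-pyran-4-one
Product: 16 6-(4-benzyloxyphenyl)-4-(tert-butyldimethylsilyloxy)-2-methylene-2H-pyran
Conditions: KHMDS, THF, −78 °C; then TBSCl, −78 to 0 °C; pentane, filtration under Ar, no aqueous work-up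
Reagents that add atoms: tert-butyldimethylsilyl chloride, CC(C)(C)[Si](C)(C)Cl
Why: γ-deprotonation of the only acidic sp3 position gives the extended enolate, and a hard bulky silyl chloride traps it on oxygen, as in silyl dienol ether formation from 6-methyl-1,3-dioxin-4-ones.

Step 11
Reactants: 11 [5-benzyloxy-2-(4-benzyloxyphenyl)-7-methoxy-4-oxo-4H-chromen-8-yl](chlorocarbonyl)ketene; 16 6-(4-benzyloxyphenyl)-4-(tert-butyldimethylsilyloxy)-2-methylene-2H-pyran
Product: 20 5-benzyloxy-2-(4-benzyloxyphenyl)-8-[2-(4-benzyloxyphenyl)-5,7-dihydroxy-4-oxo-4H-chromen-6-yl]-7-methoxy-4H-chromen-4-one, via acylketene 17 (not isolated), via enol dienylketene 18 (not isolated), via 4a-H dienone 19 (not isolated)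
Conditions: 16 (1.1 equiv) added slowly to 11, PhMe (dilute), 80 °C; then 110 °C
Reagents that add atoms: none
Why: Proposed new method: the exocyclic methylene of 16 is the terminus of an O-silylated pyrylium anhydrobase and should attack an acyl carbon of 11, because only this attack generates an aromatic 4-silyloxypyrylium ion; chloride then leaves the resulting enolate and takes the silyl group, giving acylketene 17 and TBSCl (bond C7–C8) with no HCl to protonate unreacted 16. Enolisation of the doubly activated CH2 gives dienylketene 18, a hexatriene over the ketene carbon C5, C6, C7, C8, C8a and C4a, and thermal disrotatory 6-pi electrocyclisation (equivalently, ketene acylation of the nucleophilic pyranone CH) closes ring A through the C5–C4a bond to dienone 19, which aromatises by a proton shift to the 5,7-diol 20. The closest known reaction types are the (3+3) cyclocondensation of aryl(chlorocarbonyl)ketenes with 1,3-dinucleophiles, the C-acylation of methylenepyrans and of dioxinone-derived silyl dienol ethers at the exocyclic carbon, and the dienylketene electrocyclisation that ends a Danheiser benzannulation. The step needs carbon rather than oxygen acylation, which the silyl cap and the aromatisation on carbon attack should secure, and closure at carbon, which is the only option because the oxygen that normally closes malonyl adducts to 4-hydroxy-2-pyranones is here the fully substituted ring oxygen O1. The 6-linked constitution is fixed because the aryl group sits on the central carbon of the three-carbon unit and O1 is already on C8a next to C8; no stereocentre survives (C4a of 19 is lost on aromatisation) and the biaryl axis forms as a racemate. Slow addition of 16 to hot 11 should keep 17 from meeting a second molecule of 16, and the di-ortho-substituted aryl group suppresses ketene dimerisation.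

Step 12
Reactants: 20 5-benzyloxy-2-(4-benzyloxyphenyl)-8-[2-(4-benzyloxyphenyl)-5,7-dihydroxy-4-oxo-4H-chromen-6-yl]-7-methoxy-4H-chromen-4-one
Product: 21 7'-O-methylagathisflavone
Conditions: H2 (1 atm), 10% Pd/C, THF/MeOH, rt
Reagents that add atoms: none
Why: hydrogenolysis of the three aryl benzyl ethers; the aryl methyl ether is inert, and the flavone C2–C3 double bonds should survive at atmospheric pressure if the reaction is stopped at full debenzylation.

**Compound list**

1 | 2,6-dihydroxy-4-methoxyacetophenone | CC(=O)c1c(O)cc(OC)cc1O | starting material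
2 | 1-(2-benzyloxy-6-hydroxy-4-methoxyphenyl)ethanone | CC(=O)c1c(O)cc(OC)cc1OCc2ccccc2 | intermediate
3 | 4-(benzyloxy)benzaldehyde | O=Cc1ccc(OCc2ccccc2)cc1 | starting material
4 | (E)-1-(2-benzyloxy-6-hydroxy-4-methoxyphenyl)-3-(4-benzyloxyphenyl)prop-2-en-1-one | COc1cc(O)c(C(=O)/C=C/c2ccc(OCc3ccccc3)cc2)c(OCc2ccccc2)c1 | intermediate
5 | 5-benzyloxy-2-(4-benzyloxyphenyl)-7-methoxy-4H-chromen-4-one | COc1cc(OCc4ccccc4)c2c(=O)cc(-c3ccc(OCc4ccccc4)cc3)oc2c1 | intermediate
6 | 5-benzyloxy-2-(4-benzyloxyphenyl)-8-iodo-7-methoxy-4H-chromen-4-one | COc1cc(OCc4ccccc4)c2c(=O)cc(-c3ccc(OCc4ccccc4)cc3)oc2c1I | intermediate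
7 | dimethyl malonate | COC(=O)CC(=O)OC | starting material
8 | dimethyl 2-[5-benzyloxy-2-(4-benzyloxyphenyl)-7-methoxy-4-oxo-4H-chromen-8-yl]malonate | COc1cc(OCc4ccccc4)c2c(=O)cc(-c3ccc(OCc4ccccc4)cc3)oc2c1C(C(=O)OC)C(=O)OC | intermediate
9 | 2-[5-benzyloxy-2-(4-benzyloxyphenyl)-7-methoxy-4-oxo-4H-chromen-8-yl]malonic acid | COc1cc(OCc4ccccc4)c2c(=O)cc(-c3ccc(OCc4ccccc4)cc3)oc2c1C(C(=O)O)C(=O)O | intermediate
10 | 2-[5-benzyloxy-2-(4-benzyloxyphenyl)-7-methoxy-4-oxo-4H-chromen-8-yl]malonyl dichloride | COc1cc(OCc4ccccc4)c2c(=O)cc(-c3ccc(OCc4ccccc4)cc3)oc2c1C(C(=O)Cl)C(=O)Cl | intermediate (not isolated)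
11 | [5-benzyloxy-2-(4-benzyloxyphenyl)-7-methoxy-4-oxo-4H-chromen-8-yl](chlorocarbonyl)ketene | COc1cc(OCc4ccccc4)c2c(=O)cc(-c3ccc(OCc4ccccc4)cc3)oc2c1C(=C=O)C(=O)Cl | intermediate
12 | acetylacetone (pentane-2,4-dione) | CC(=O)CC(C)=O | starting material
13 | methyl 4-(benzyloxy)benzoate | COC(=O)c1ccc(OCc2ccccc2)cc1 | starting material
14 | 1-(4-benzyloxyphenyl)hexane-1,3,5-trione | CC(=O)CC(=O)CC(=O)c1ccc(OCc2ccccc2)cc1 | intermediate
15 | 2-(4-benzyloxyphenyl)-6-methyl-4H-pyran-4-one | Cc1cc(=O)cc(-c2ccc(OCc3ccccc3)cc2)o1 | intermediate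
16 | 6-(4-benzyloxyphenyl)-4-(tert-butyldimethylsilyloxy)-2-methylene-2H-pyran | C=C1C=C(O[Si](C)(C)C(C)(C)C)C=C(c2ccc(OCc3ccccc3)cc2)O1 | intermediate
17 | acylketene: 2-(flavon-8-yl)-4-[6-(4-benzyloxyphenyl)-4-oxo-4H-pyran-2-yl]-3-oxobut-1-en-1-one (flavon-8-yl as in 11) | COc1cc(OCc4ccccc4)c2c(=O)cc(-c3ccc(OCc4ccccc4)cc3)oc2c1C(=C=O)C(=O)Cc1cc(=O)cc(-c2ccc(OCc3ccccc3)cc2)o1 | intermediate (not isolated)
18 | enol dienylketene: (E)-enol of 17, with C6 and the pyranone carbon cis on the C7=C8 double bond | COc1cc(OCc4ccccc4)c2c(=O)cc(-c3ccc(OCc4ccccc4)cc3)oc2c1C(=C=O)/C(O)=C\c1cc(=O)cc(-c2ccc(OCc3ccccc3)cc2)o1 | intermediate (not isolated)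
19 | 4a-H dienone: 6-(flavon-8-yl)-2-(4-benzyloxyphenyl)-7-hydroxy-4aH-chromene-4,5-dione (racemic at the transient sp3 C4a) | COc1cc(OCc4ccccc4)c2c(=O)cc(-c3ccc(OCc4ccccc4)cc3)oc2c1C1=C(O)C=C2OC(c3ccc(OCc4ccccc4)cc3)=CC(=O)C2C1=O | intermediate (not isolated)
20 | 5-benzyloxy-2-(4-benzyloxyphenyl)-8-[2-(4-benzyloxyphenyl)-5,7-dihydroxy-4-oxo-4H-chromen-6-yl]-7-methoxy-4H-chromen-4-one | COc1cc(OCc4ccccc4)c2c(=O)cc(-c3ccc(OCc4ccccc4)cc3)oc2c1-c1c(O)cc2oc(-c3ccc(OCc4ccccc4)cc3)cc(=O)c2c1O | intermediate
21 | 7'-O-methylagathisflavone | COc1cc(O)c2c(=O)cc(-c3ccc(O)cc3)oc2c1-c1c(O)cc2oc(-c3ccc(O)cc3)cc(=O)c2c1O | target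

**Step count and risks**

Total step count: 12. Longest linear sequence: 9 steps (steps 1 to 7, then 11 and 12); the pyranone branch (steps 8 to 10) joins at step 11.

Steps most likely to fail:

Step 11 (proposed new method). The acylketene may be intercepted by a second molecule of the methylenepyran or by the phenols of the product before it closes. The methylenepyran may also be desilylated by adventitious acid instead of being acylated at carbon, or enolisation and closure may be slower than ketene oligomerisation. The fallback is a cross-coupling of two complete flavones by known chemistry; it sets out from 6 and comes back at 21.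
- Miyaura borylation of 6 (B2pin2, PdCl2(dppf), KOAc, dioxane, 90 °C) should give 5-benzyloxy-2-(4-benzyloxyphenyl)-7-methoxy-8-(4,4,5,5-tetramethyl-1,3,2-dioxaborolan-2-yl)-4H-chromen-4-one F1.
- Commercial apigenin (O=c1cc(-c2ccc(O)cc2)oc2cc(O)cc(O)c12) is benzylated at O7 and O4' (BnBr, K2CO3, DMF; the chelated 5-hydroxyl stays free) to 7-benzyloxy-2-(4-benzyloxyphenyl)-5-hydroxy-4H-chromen-4-one F2.
- Iodination directed to C6 by the free 5-hydroxyl (benzyltrimethylammonium dichloroiodate, CaCO3, CH2Cl2/MeOH) gives 7-benzyloxy-2-(4-benzyloxyphenyl)-5-hydroxy-6-iodo-4H-chromen-4-one F3.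
- Suzuki–Miyaura coupling of F1 with F3 under conditions for hindered biaryls (Pd(OAc)2, SPhos, K3PO4, PhMe/H2O, 100 °C) should give 5-benzyloxy-8-[7-benzyloxy-2-(4-benzyloxyphenyl)-5-hydroxy-4-oxo-4H-chromen-6-yl]-2-(4-benzyloxyphenyl)-7-methoxy-4H-chromen-4-one F4.
- Hydrogenolysis of its four benzyl ethers (H2, 10% Pd/C) gives 21.

Step 7. Oxalyl chloride may also activate the flavone carbonyl as a chloropyrylium salt, the HCl released may cleave the acid-labile 5-benzyl ether, and the malonic acid may decarboxylate before it is chlorinated. The fallback sets out from 9 and comes back at 11. The acid chloride is formed with 1-chloro-N,N,2-trimethylprop-1-en-1-amine (2.1 equiv, CH2Cl2, 0 °C). This reagent reacts only with the carboxyl O–H groups, transfers chloride without releasing HCl, CO or CO2, and cannot attack the pyranone carbonyl. It should give dichloride 10, which is dehydrochlorinated without base (PhMe, 60 to 80 °C, reduced pressure) to 11. The amide by-product is removed by trituration with dry pentane. No compound outside the list arises (F0).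

Step 10. The extended enolate may be silylated at carbon, deprotonation may be incomplete, or the silyl group may be lost by hydrolysis during isolation. The fallback reverses the order of events (soft enolisation); it sets out from 15 and comes back at 16. TBSOTf (CH2Cl2, 0 °C) first silylates the carbonyl oxygen to give 2-(4-benzyloxyphenyl)-4-(tert-butyldimethylsilyloxy)-6-methylpyrylium triflate F5, so silicon can only be on oxygen. The now acidic methyl group is then deprotonated with i-Pr2NEt, as in the formation of pyrylium anhydrobases. Precipitation of the ammonium triflate with pentane leaves 16, which can be carried into step 11 as a solution.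

**Further compounds**

F1 | step 11 | 5-benzyloxy-2-(4-benzyloxyphenyl)-7-methoxy-8-(4,4,5,5-tetramethyl-1,3,2-dioxaborolan-2-yl)-4H-chromen-4-one | COc1cc(OCc4ccccc4)c2c(=O)cc(-c3ccc(OCc4ccccc4)cc3)oc2c1B5OC(C)(C)C(C)(C)O5
F2 | step 11 | 7-benzyloxy-2-(4-benzyloxyphenyl)-5-hydroxy-4H-chromen-4-one | O=c1cc(-c2ccc(OCc3ccccc3)cc2)oc2cc(OCc3ccccc3)cc(O)c12
F3 | step 11 | 7-benzyloxy-2-(4-benzyloxyphenyl)-5-hydroxy-6-iodo-4H-chromen-4-one | O=c1cc(-c2ccc(OCc3ccccc3)cc2)oc2cc(OCc3ccccc3)c(I)c(O)c12
F4 | step 11 | 5-benzyloxy-8-[7-benzyloxy-2-(4-benzyloxyphenyl)-5-hydroxy-4-oxo-4H-chromen-6-yl]-2-(4-benzyloxyphenyl)-7-methoxy-4H-chromen-4-one | COc1cc(OCc4ccccc4)c2c(=O)cc(-c3ccc(OCc4ccccc4)cc3)oc2c1-c1c(OCc4ccccc4)cc2oc(-c3ccc(OCc4ccccc4)cc3)cc(=O)c2c1O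
F0 | step 7 | none | none
F5 | step 10 | 2-(4-benzyloxyphenyl)-4-(tert-butyldimethylsilyloxy)-6-methylpyrylium trifluoromethanesulfonate | Cc1cc(O[Si](C)(C)C(C)(C)C)cc(-c2ccc(OCc3ccccc3)cc2)[o+]1.[O-]S(=O)(=O)C(F)(F)F
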